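In a closed flask the charged reagent stays countable: it is either free or sits in a product.

| setting | ochre | teal | summer | dawn |
|---|---|---|---|---|
| substrate | 0.28 M | 0.28 M | 0.28 M | 0.28 M |
| reagent | 1.6 equiv | 1.8 equiv | 2.00 equiv | 2.40 equiv |
| remark | run made earlier | run made earlier |  |  |
| time |  |  | 20 min | 20 min |

| run | time / min | substrate / % | side product / % | tetra adduct / % | triple product / % |
|---|---|---|---|---|---|
| ochre | 2.50 | 20.6 | 45.3 | 3.8 | 6.0 |
| ochre | 8.00 | 21.3 | 61.0 | 3.1 | 8.0 |
| ochre | 12.0 | 20.5 | 59.7 | 2.3 | 7.0 |
| ochre | 20.0 | 22.3 | 59.7 | 1.5 | 6.6 |
| teal | 1.50 | 15.7 | 36.4 | 2.0 | 9.5 |
| teal | 4.00 | 14.4 | 60.0 | 4.5 | 8.7 |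
| teal | 8.00 | 14.7 | 65.0 | 3.3 | 7.7 |
| teal | 20.0 | 13.7 | 65.1 | 5.3 | 10.4 |

(scatter of a reading: 1 percentage point)

- which of these there is most of at the end, counted by the substrate in it, summer (side product / substrate / triple product / tetra adduct)
- which of these there is most of at the end, counted by the substrate in it, dawn (side product / substrate / triple product / tetra adduct)
- amount of the one of these that there is most of at the end, in percent of the substrate charged, summer
- amount of the one of these that there is most of at the end, in percent of the substrate charged, dawn



I count 2 reagent in side product, 3 in triple product, 4 in tetra adduct and one in the unseen remainder of the substrate. Per substrate charged: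

equivalents charged = [free reagent] + [unseen] + 2[side product] + 3[triple product] + 4[tetra adduct]

Ochre and teal look nearly the same, yet ochre ends with 22.3% substrate and teal with 13.7%. Their last readings count 1.55 equivalents bound in ochre, against 1.6 equiv charged, and 1.88 in teal, against 1.8 equiv. So I can't tell free reagent from zero in either, and each flask stands where its charge is bound.

Dawn is charged 0.400 above two equivalents. This overhang, the equivalents charged above two, follows from taking twice the substrate balance away:

overhang = [free reagent] + [triple product] + 2[tetra adduct] − 2[substrate] − [unseen]

Between ochre and teal the overhang moves by 0.200, and the substrate term takes up 0.172 of that. Dawn's overhang is positive, so I assume free reagent, substrate and unseen are nearly gone. Side product then lies between 60.0%, if triple product takes the overhang, and 80.0%, if tetra adduct does, and it leads. Summer's overhang is 0 and gives no such range, so I go by teal, where side product leads.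

The forecast names side product for summer at 67% and side product for dawn at 63%, a single figure inside my range. It adds: “Twenty minutes is enough time for both.”

The flasks give side product at 69.5% in summer and side product at 69.5% at dawn, so the forecast is 6.5 percentage points low at dawn.

    reagent + double product → triple product (k = 0.0460 /M/s)
    substrate + reagent → single product (k = 0.200 /M/s)
    double product → side product (k = 0.0110 /s)
    reagent + triple product → tetra adduct (k = 0.0920 /M/s)
    reagent + single product → double product (k = 0.620 /M/s)

Dawn's side product stands 9.5 points above the lower end of my range and 10 points below the upper end, with 11.1% triple product and 16.6% tetra adduct beside it. Side product stands that high because reagent is used up during the run: the same run with reagent not consumed ends at 26.2%, against 69.5%.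

Take dawn's recipe at 0.11 M substrate. The equivalents are held, so the overhang is again 0.400 and the range 60.0% to 80.0%. That flask ends with 78.7% side product, 15.9% tetra adduct and 4.46% triple product.

The data stem from a simulated flask for substances that don't exist; scatter was added.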